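**Plan**

1. Numbering: the ten-membered ring runs from the methylidene carbon C1 to C10 (C5 = C(CH3)OH, C7 = CH–O-aroyl, C8 = CH–iPr, C9 = CHOH). The enabling feature is that sp2 C1 and the C5–C6 edge are 1,5-related across the bare C2–C4 methylenes, the imprint of a cyclodec-5-en-1-one and hence of a 1-vinyl-2-isopropenylcyclohexanol.
2. Retrosynthetic cuts, in order: the C7–O aroyl ester; C5–OH and C6–H (back to the C5=C6 alkene through its epoxide); C1=CH2 (back to the C1 ketone); ring bond C3–C4 with reconnection of C1–C6 (retro-oxy-Cope) down to a cyclohexane; then the vinyl–C1 and isopropenyl–C6 bonds and the arene–isopropyl bond.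
3. Forward: phloroglucinol is isopropylated and hydrogenated to the all-cis cyclohexanetriol (six-membered ring, C7–C9 triad in place). The ring is desymmetrised, oxidised at the unhindered carbinol, α-isopropenylated and vinylated. The ten-membered ring then arises in one step from the six-membered ring by anionic oxy-Cope ring expansion.
4. Stereochemistry: the relative configuration of C7/C8/C9 comes from cis-hydrogenation of the arene. The absolute configuration comes from lipase desymmetrisation of a meso diol, with TES and TBS then marking O7 and O9. The trans-1,2-dialkenyl arrangement comes from an equatorial isopropenyl group and equatorial vinyl addition. The E-C5=C6 alkene comes from the chair transition state. C5 comes from C7-hydroxyl-directed epoxidation under A1,3 control and hydride opening at C6.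
5. End game: methylenation of C1, TES removal, epoxidation, reduction, acylation of C7–OH with silyl-protected 4-hydroxybenzoic acid, global desilylation.

Key step: step 13

**Remarks before the steps**

- Numbering of six-membered intermediates (kept constant): C1 = carbon that becomes the ketone, C3 = carbinol carbon that becomes C7, C4 = isopropyl-bearing carbon (later C8), C5 = carbinol carbon that becomes C9.
- Assumption: the lipase shows the usual preference for the R-configured secondary carbinol and acetylates O–C3; if it chooses O–C5, steps 5 and 7 are run with TESOTf first and TBSOTf second.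
- Assumption: the (R,R)-amide is the enantiomer of the base that removes the C2 proton of 11; if the sense is opposite, the (S,S)-amide is used.

**Route**

Step 1
Reactants: 1 phloroglucinol; 2 propan-2-ol
Product: 3 2-isopropylbenzene-1,3,5-triol
Conditions: i-PrOH (1 equiv), 1 (3 equiv), MeSO3H, 60 °C
Reagents that add atoms: propan-2-ol, CC(C)O
Why: Friedel–Crafts alkylation: the acid-generated isopropyl cation attacks the strongly activated arene, whose three free positions are equivalent, so one constitution results, and the excess of 1 holds back polyalkylation.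

Step 2
Reactants: 3 2-isopropylbenzene-1,3,5-triol
Product: 4 all-cis-2-isopropylcyclohexane-1,3,5-triol (meso)
Conditions: H2 (80 bar), 5% Rh/Al2O3, EtOH, 60 °C
Reagents that add atoms: none
Why: Heterogeneous arene hydrogenation delivers all six hydrogens from the catalyst-bound face, so the three hydroxyls and the isopropyl group should end up mutually cis, which fixes the relative configuration of the later C7–C9 triad.

Step 3
Reactants: 4 all-cis-2-isopropylcyclohexane-1,3,5-triol
Product: 5 all-cis-3,5-dihydroxy-4-isopropylcyclohexyl pivalate (meso)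
Conditions: t-BuCOCl (1.05 equiv), pyridine, CH2Cl2, −20 °C
Reagents that add atoms: pivaloyl chloride, CC(C)(C)C(=O)Cl
Why: Regioselective acylation: the bulky acyl chloride should take only the C1 hydroxyl, which has two methylene neighbours, while the C3 and C5 hydroxyls are shielded by the adjacent isopropyl group.

Step 4
Reactants: 5 all-cis-3,5-dihydroxy-4-isopropylcyclohexyl pivalate
Product: 6 (1R,3R,4S,5S)-3-acetoxy-5-hydroxy-4-isopropylcyclohexyl pivalate
Conditions: Burkholderia cepacia lipase (immobilised), vinyl acetate, t-BuOMe, 35 °C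
Reagents that add atoms: vinyl acetate, CC(=O)OC=C
Why: Lipase-catalysed enantiotopos-selective transesterification (desymmetrisation of a meso diol) with an irreversible acyl donor; the enzyme distinguishes the two enantiotopic carbinols and thereby sets the absolute configuration of the whole route.

Step 5
Reactants: 6 (1R,3R,4S,5S)-3-acetoxy-5-hydroxy-4-isopropylcyclohexyl pivalate
Product: 7 (1S,3R,4R,5S)-3-acetoxy-5-(tert-butyldimethylsilyloxy)-4-isopropylcyclohexyl pivalate
Conditions: TBSOTf, 2,6-lutidine, CH2Cl2, −78 → 0 °C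
Reagents that add atoms: tert-butyldimethylsilyl triflate, CC(C)(C)[Si](C)(C)OS(=O)(=O)C(F)(F)F
Why: Silylation of the remaining hindered secondary hydroxyl with a silyl triflate and a non-nucleophilic base, a standard protection that both esters tolerate.

Step 6
Reactants: 7 (1S,3R,4R,5S)-3-acetoxy-5-(tert-butyldimethylsilyloxy)-4-isopropylcyclohexyl pivalate
Product: 8 (1S,3R,4R,5S)-5-(tert-butyldimethylsilyloxy)-3-hydroxy-4-isopropylcyclohexyl pivalate
Conditions: K2CO3 (cat.), MeOH, 0 °C
Reagents that add atoms: none
Why: Transesterification (methanolysis) removes the acetate while the hindered pivalate and the TBS ether stay; cold, catalytic carbonate is chosen to keep 1,3-silyl migration, which would erode the enantiomeric purity, at bay.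

Step 7
Reactants: 8 (1S,3R,4R,5S)-5-(tert-butyldimethylsilyloxy)-3-hydroxy-4-isopropylcyclohexyl pivalate
Product: 9 (1S,3R,4R,5S)-5-(tert-butyldimethylsilyloxy)-4-isopropyl-3-(triethylsilyloxy)cyclohexyl pivalate
Conditions: TESOTf, 2,6-lutidine, CH2Cl2, −78 °C
Reagents that add atoms: triethylsilyl triflate, CC[Si](CC)(CC)OS(=O)(=O)C(F)(F)F
Why: Triethylsilyl protection gives the oxygen that later becomes O7 a group that can be removed in the presence of the TBS ether on the later O9.

Step 8
Reactants: 9 (1S,3R,4R,5S)-5-(tert-butyldimethylsilyloxy)-4-isopropyl-3-(triethylsilyloxy)cyclohexyl pivalate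
Product: 10 (1S,3R,4R,5S)-5-(tert-butyldimethylsilyloxy)-4-isopropyl-3-(triethylsilyloxy)cyclohexan-1-ol
Conditions: i-Bu2AlH (2.5 equiv), CH2Cl2, −78 → −40 °C; aqueous tartrate work-up
Reagents that add atoms: none
Why: Reductive cleavage of the pivalate with an aluminium hydride leaves both silyl ethers untouched and frees the unhindered C1 carbinol.

Step 9
Reactants: 10 (1S,3R,4R,5S)-5-(tert-butyldimethylsilyloxy)-4-isopropyl-3-(triethylsilyloxy)cyclohexan-1-ol
Product: 11 (3R,4R,5S)-5-(tert-butyldimethylsilyloxy)-4-isopropyl-3-(triethylsilyloxy)cyclohexan-1-one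
Conditions: Dess–Martin periodinane, CH2Cl2, rt
Reagents that add atoms: none
Why: Dess–Martin oxidation runs under neutral to weakly acidic conditions, so the β,β′-bis(silyloxy) ketone should form without β-elimination.

Step 10
Reactants: 11 (3R,4R,5S)-5-(tert-butyldimethylsilyloxy)-4-isopropyl-3-(triethylsilyloxy)cyclohexan-1-one
Product: 13 (3S,4S,5S)-5-(tert-butyldimethylsilyloxy)-4-isopropyl-3-(triethylsilyloxy)-1-(trimethylsilyloxy)cyclohex-1-ene, via lithium enolate 12 (not isolated)
Conditions: (R,R)-[PhCH(Me)]2NLi (from the amine and n-BuLi), TMSCl present from the start, THF, −100 → −78 °C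
Reagents that add atoms: chlorotrimethylsilane, C[Si](C)(C)Cl
Why: Deprotonation by a chiral lithium amide with in situ silyl chloride quench is the established way to tell apart the two α-methylenes of a cyclohexanone that are related by a (here near-) mirror plane; the base should choose C2 over C6, and the enolate is silylated before it can expel the C3 silyloxy group.

Step 11
Reactants: 13 (3S,4S,5S)-5-(tert-butyldimethylsilyloxy)-4-isopropyl-3-(triethylsilyloxy)-1-(trimethylsilyloxy)cyclohex-1-ene; 14 2-bromopropene
Product: 16 (2R,3S,4S,5S)-5-(tert-butyldimethylsilyloxy)-4-isopropyl-2-(prop-1-en-2-yl)-3-(triethylsilyloxy)cyclohexan-1-one, via tin enolate 15 (not isolated)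
Conditions: 2-bromopropene, Bu3SnF, Pd2(dba)3 (cat.), P(t-Bu)3 (cat.), toluene, 70 °C
Reagents that add atoms: 2-bromopropene, C=C(C)Br
Why: Palladium-catalysed α-alkenylation of a ketone through its tin enolate, generated regiospecifically from the silyl enol ether by Bu3SnF, with a 1-bromoalkene; no strongly basic enolate is present, and the new, epimerisable C2 centre should settle with the isopropenyl group equatorial and trans to the C3 silyloxy group.

Step 12
Reactants: 16 (2R,3S,4S,5S)-5-(tert-butyldimethylsilyloxy)-4-isopropyl-2-(prop-1-en-2-yl)-3-(triethylsilyloxy)cyclohexan-1-one; 17 vinylmagnesium bromide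
Product: 18 (1R,2R,3S,4S,5S)-5-(tert-butyldimethylsilyloxy)-4-isopropyl-2-(prop-1-en-2-yl)-3-(triethylsilyloxy)-1-vinylcyclohexan-1-ol
Conditions: CH2=CHMgBr, CeCl3, THF, −78 °C
Reagents that add atoms: vinylmagnesium bromide, C=C[Mg]Br
Why: 1,2-Addition of the weakly basic vinylcerium reagent avoids enolisation; equatorial attack on the chair with equatorial isopropenyl should give the axial alcohol with vinyl trans to isopropenyl (C1 R), the minor epimer being removed by chromatography.

Step 13
Reactants: 18 (1R,2R,3S,4S,5S)-5-(tert-butyldimethylsilyloxy)-4-isopropyl-2-(prop-1-en-2-yl)-3-(triethylsilyloxy)-1-vinylcyclohexan-1-ol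
Product: 21 (5E,7R,8S,9S)-9-(tert-butyldimethylsilyloxy)-8-isopropyl-5-methyl-7-(triethylsilyloxy)cyclodec-5-en-1-one, via potassium alkoxide 19 (not isolated), via potassium enolate 20 (not isolated)
Conditions: KH, 18-crown-6, THF, 0 °C → rt; AcOH, −78 °C
Reagents that add atoms: none
Why: KH with 18-crown-6 turns 18 into the dissociated potassium alkoxide 19, whose C1–C2 ring bond is weakened enough for a concerted [3,3] sigmatropic shift near room temperature: the vinyl and isopropenyl termini join (the new C3–C4 bond of the product) while the C1–C2 bond of the cyclohexane breaks, giving enolate 20 and, on cold protonation, ketone 21. This is the anionic oxy-Cope rearrangement of a trans-1,2-dialkenylcyclohexanol, the standard entry to (E)-cyclodec-5-enones. The ten-membered ring is thus closed by four-atom ring expansion of the six-membered ring through a six-centre chair transition state, not by end-to-end cyclisation, so no high dilution is needed. No stereocentre is created: the C7–C9 triad lies outside the reacting array and is carried through unchanged, and the only new stereochemical element, the E geometry of C5=C6, follows from the chair transition state in which both alkenyl groups are equatorial. The selectivity needed is E over Z and a regiodefined C1–C2 enolate; the first is secured by the trans-diequatorial vinyl and isopropenyl groups of 18, and the second by the mechanism itself, which keeps the enolate away from C10 so that the C9 silyloxy group is not expelled before the acetic acid quench. Both silyl ethers are trans to the axial alkoxide, so silyl migration onto it is geometrically disfavoured.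

Step 14
Reactants: 21 (5E,7R,8S,9S)-9-(tert-butyldimethylsilyloxy)-8-isopropyl-5-methyl-7-(triethylsilyloxy)cyclodec-5-en-1-one
Product: 22 (5E,7R,8S,9S)-9-(tert-butyldimethylsilyloxy)-8-isopropyl-5-methyl-1-methylidene-7-(triethylsilyloxy)cyclodec-5-ene
Conditions: Cp2TiMe2, toluene, 65 °C, dark
Reagents that add atoms: dimethyltitanocene, [CH3-].[CH3-].[Ti+4].[cH-]1cccc1.[cH-]1cccc1
Why: Petasis methylenation: the titanium methylidene generated thermally from Cp2TiMe2 olefinates the ketone under neutral, non-basic conditions, so the C9 silyloxy group β to the carbonyl is not eliminated and no enolate-driven transannular reaction can start.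

Step 15
Reactants: 22 (5E,7R,8S,9S)-9-(tert-butyldimethylsilyloxy)-8-isopropyl-5-methyl-1-methylidene-7-(triethylsilyloxy)cyclodec-5-ene
Product: 23 (5E,7R,8R,9S)-9-(tert-butyldimethylsilyloxy)-8-isopropyl-5-methyl-1-methylidenecyclodec-5-en-7-ol
Conditions: PPTS (cat.), MeOH–CH2Cl2, 0 °C
Reagents that add atoms: none
Why: Mild acid-catalysed methanolysis cleaves the triethylsilyl ether selectively, the more hindered and more robust TBS ether at C9 being retained.

Step 16
Reactants: 23 (5E,7R,8R,9S)-9-(tert-butyldimethylsilyloxy)-8-isopropyl-5-methyl-1-methylidenecyclodec-5-en-7-ol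
Product: 24 (5R,6R,7S,8R,9S)-9-(tert-butyldimethylsilyloxy)-5,6-epoxy-8-isopropyl-5-methyl-1-methylidenecyclodecan-7-ol
Conditions: VO(acac)2 (cat.), t-BuOOH, CH2Cl2, 0 °C
Reagents that add atoms: tert-butyl hydroperoxide, CC(C)(C)OO
Why: Vanadium-catalysed hydroxyl-directed epoxidation: only C5=C6 is allylic to the free hydroxyl, and with C7–H eclipsing the double bond to avoid A1,3 strain with the C5 methyl the hydroxyl lies on the outer face of the E-cycloalkene, so oxygen should be delivered there and C5 set as R.

Step 17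
Reactants: 24 (5R,6R,7S,8R,9S)-9-(tert-butyldimethylsilyloxy)-5,6-epoxy-8-isopropyl-5-methyl-1-methylidenecyclodecan-7-ol
Product: 25 (5R,7R,8R,9S)-9-(tert-butyldimethylsilyloxy)-8-isopropyl-5-methyl-1-methylidenecyclodecane-5,7-diol
Conditions: NaAlH2(OCH2CH2OMe)2, THF, 0 °C → rt
Reagents that add atoms: none
Why: Reductive opening of a 2,3-epoxy alcohol with NaAlH2(OCH2CH2OMe)2: hydride is delivered intramolecularly from the C7 alkoxyaluminate to the proximal and less substituted C6, giving the 1,3-diol with the C5 configuration retained.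

Step 18
Reactants: 26 4-hydroxybenzoic acid
Product: 28 4-(tert-butyldimethylsilyloxy)benzoic acid, via silyl ester 27 (not isolated)
Conditions: TBSCl (2.2 equiv), imidazole, DMF, rt; then AcOH–H2O–THF, rt
Reagents that add atoms: tert-butyldimethylsilyl chloride, CC(C)(C)[Si](C)(C)Cl
Why: Silylation of both acidic groups followed by mild hydrolysis of the labile silyl ester leaves the phenol protected and the acid free.

Step 19
Reactants: 25 (5R,7R,8R,9S)-9-(tert-butyldimethylsilyloxy)-8-isopropyl-5-methyl-1-methylidenecyclodecane-5,7-diol; 28 4-(tert-butyldimethylsilyloxy)benzoic acid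
Product: 30 (5R,7R,8R,9S)-9-(tert-butyldimethylsilyloxy)-5-hydroxy-8-isopropyl-5-methyl-1-methylidenecyclodec-7-yl 4-(tert-butyldimethylsilyloxy)benzoate, via mixed anhydride 29 (not isolated)
Conditions: 28, 2,4,6-Cl3C6H2COCl, Et3N, THF, rt; then 25, DMAP, toluene, rt
Reagents that add atoms: 4-(tert-butyldimethylsilyloxy)benzoic acid, CC(C)(C)[Si](C)(C)Oc1ccc(C(=O)O)cc1
Why: Yamaguchi esterification via the mixed anhydride acylates the only reactive hydroxyl, the secondary C7–OH, since the C5 hydroxyl is tertiary and O9 is silylated.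

Step 20
Reactants: 30 (5R,7R,8R,9S)-9-(tert-butyldimethylsilyloxy)-5-hydroxy-8-isopropyl-5-methyl-1-methylidenecyclodec-7-yl 4-(tert-butyldimethylsilyloxy)benzoate
Product: 31 (5R,7R,8S,9S)-5,9-dihydroxy-8-isopropyl-5-methyl-1-methylidenecyclodec-7-yl 4-hydroxybenzoate (CNP0293401.1)
Conditions: HF·pyridine, pyridine, THF, 0 °C → rt
Reagents that add atoms: none
Why: Fluoride-mediated cleavage of the aryl and the C9 silyl ethers under buffered, non-basic conditions, which should avoid acyl migration from O7 to O9 or O5 and spare the tertiary alcohol and the exocyclic alkene.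

**Compound list**

1 | phloroglucinol | Oc1cc(O)cc(O)c1 | starting material
2 | propan-2-ol | CC(C)O | starting material
3 | 2-isopropylbenzene-1,3,5-triol | CC(C)c1c(O)cc(O)cc1O | intermediate
4 | all-cis-2-isopropylcyclohexane-1,3,5-triol (meso) | O[C@H]1C[C@@H](O)[C@@H](C(C)C)[C@@H](O)C1 | intermediate
5 | all-cis-3,5-dihydroxy-4-isopropylcyclohexyl pivalate (meso) | CC(C)(C)C(=O)O[C@H]1C[C@@H](O)[C@@H](C(C)C)[C@@H](O)C1 | intermediate
6 | (1R,3R,4S,5S)-3-acetoxy-5-hydroxy-4-isopropylcyclohexyl pivalate | CC(C)(C)C(=O)O[C@H]1C[C@@H](OC(C)=O)[C@@H](C(C)C)[C@@H](O)C1 | intermediate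
7 | (1S,3R,4R,5S)-3-acetoxy-5-(tert-butyldimethylsilyloxy)-4-isopropylcyclohexyl pivalate | CC(C)(C)C(=O)O[C@H]1C[C@@H](OC(C)=O)[C@@H](C(C)C)[C@@H](O[Si](C)(C)C(C)(C)C)C1 | intermediate
8 | (1S,3R,4R,5S)-5-(tert-butyldimethylsilyloxy)-3-hydroxy-4-isopropylcyclohexyl pivalate | CC(C)(C)C(=O)O[C@H]1C[C@@H](O)[C@@H](C(C)C)[C@@H](O[Si](C)(C)C(C)(C)C)C1 | intermediate
9 | (1S,3R,4R,5S)-5-(tert-butyldimethylsilyloxy)-4-isopropyl-3-(triethylsilyloxy)cyclohexyl pivalate | CC(C)(C)C(=O)O[C@H]1C[C@@H](O[Si](CC)(CC)CC)[C@@H](C(C)C)[C@@H](O[Si](C)(C)C(C)(C)C)C1 | intermediate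
10 | (1S,3R,4R,5S)-5-(tert-butyldimethylsilyloxy)-4-isopropyl-3-(triethylsilyloxy)cyclohexan-1-ol | O[C@H]1C[C@@H](O[Si](CC)(CC)CC)[C@@H](C(C)C)[C@@H](O[Si](C)(C)C(C)(C)C)C1 | intermediate
11 | (3R,4R,5S)-5-(tert-butyldimethylsilyloxy)-4-isopropyl-3-(triethylsilyloxy)cyclohexan-1-one | O=C1C[C@@H](O[Si](CC)(CC)CC)[C@@H](C(C)C)[C@@H](O[Si](C)(C)C(C)(C)C)C1 | intermediate
12 | lithium C1–C2 enolate of 11 | [Li+].[O-]C1=C[C@@H](O[Si](CC)(CC)CC)[C@@H](C(C)C)[C@@H](O[Si](C)(C)C(C)(C)C)C1 | intermediate (not isolated)
13 | (3S,4S,5S)-5-(tert-butyldimethylsilyloxy)-4-isopropyl-3-(triethylsilyloxy)-1-(trimethylsilyloxy)cyclohex-1-ene | C[Si](C)(C)OC1=C[C@@H](O[Si](CC)(CC)CC)[C@@H](C(C)C)[C@@H](O[Si](C)(C)C(C)(C)C)C1 | intermediate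
14 | 2-bromopropene | C=C(C)Br | starting material
15 | tributylstannyl C1–C2 enolate of 11 | CCCC[Sn](CCCC)(CCCC)OC1=C[C@@H](O[Si](CC)(CC)CC)[C@@H](C(C)C)[C@@H](O[Si](C)(C)C(C)(C)C)C1 | intermediate (not isolated)
16 | (2R,3S,4S,5S)-5-(tert-butyldimethylsilyloxy)-4-isopropyl-2-(prop-1-en-2-yl)-3-(triethylsilyloxy)cyclohexan-1-one | C=C(C)[C@@H]1[C@@H](O[Si](CC)(CC)CC)[C@@H](C(C)C)[C@@H](O[Si](C)(C)C(C)(C)C)CC1=O | intermediate
17 | vinylmagnesium bromide | C=C[Mg]Br | starting material
18 | (1R,2R,3S,4S,5S)-5-(tert-butyldimethylsilyloxy)-4-isopropyl-2-(prop-1-en-2-yl)-3-(triethylsilyloxy)-1-vinylcyclohexan-1-ol | C=C(C)[C@@H]1[C@@H](O[Si](CC)(CC)CC)[C@@H](C(C)C)[C@@H](O[Si](C)(C)C(C)(C)C)C[C@@]1(O)C=C | intermediate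
19 | potassium alkoxide of 18 | [K+].C=C(C)[C@@H]1[C@@H](O[Si](CC)(CC)CC)[C@@H](C(C)C)[C@@H](O[Si](C)(C)C(C)(C)C)C[C@@]1([O-])C=C | intermediate (not isolated)
20 | potassium C1–C2 enolate of 21 | [K+].[O-]/C1=C\CC/C(C)=C/[C@@H](O[Si](CC)(CC)CC)[C@@H](C(C)C)[C@@H](O[Si](C)(C)C(C)(C)C)C1 | intermediate (not isolated)
21 | (5E,7R,8S,9S)-9-(tert-butyldimethylsilyloxy)-8-isopropyl-5-methyl-7-(triethylsilyloxy)cyclodec-5-en-1-one | O=C1CCC/C(C)=C/[C@@H](O[Si](CC)(CC)CC)[C@@H](C(C)C)[C@@H](O[Si](C)(C)C(C)(C)C)C1 | intermediate
22 | (5E,7R,8S,9S)-9-(tert-butyldimethylsilyloxy)-8-isopropyl-5-methyl-1-methylidene-7-(triethylsilyloxy)cyclodec-5-ene | C=C1CCC/C(C)=C/[C@@H](O[Si](CC)(CC)CC)[C@@H](C(C)C)[C@@H](O[Si](C)(C)C(C)(C)C)C1 | intermediate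
23 | (5E,7R,8R,9S)-9-(tert-butyldimethylsilyloxy)-8-isopropyl-5-methyl-1-methylidenecyclodec-5-en-7-ol | C=C1CCC/C(C)=C/[C@@H](O)[C@@H](C(C)C)[C@@H](O[Si](C)(C)C(C)(C)C)C1 | intermediate
24 | (5R,6R,7S,8R,9S)-9-(tert-butyldimethylsilyloxy)-5,6-epoxy-8-isopropyl-5-methyl-1-methylidenecyclodecan-7-ol | C=C1CCC[C@@]2(C)O[C@@H]2[C@@H](O)[C@@H](C(C)C)[C@@H](O[Si](C)(C)C(C)(C)C)C1 | intermediate
25 | (5R,7R,8R,9S)-9-(tert-butyldimethylsilyloxy)-8-isopropyl-5-methyl-1-methylidenecyclodecane-5,7-diol | C=C1CCC[C@@](C)(O)C[C@@H](O)[C@@H](C(C)C)[C@@H](O[Si](C)(C)C(C)(C)C)C1 | intermediate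
26 | 4-hydroxybenzoic acid | O=C(O)c1ccc(O)cc1 | starting material
27 | tert-butyldimethylsilyl 4-(tert-butyldimethylsilyloxy)benzoate | CC(C)(C)[Si](C)(C)OC(=O)c1ccc(O[Si](C)(C)C(C)(C)C)cc1 | intermediate (not isolated)
28 | 4-(tert-butyldimethylsilyloxy)benzoic acid | CC(C)(C)[Si](C)(C)Oc1ccc(C(=O)O)cc1 | intermediate
29 | 4-(tert-butyldimethylsilyloxy)benzoic 2,4,6-trichlorobenzoic anhydride | CC(C)(C)[Si](C)(C)Oc1ccc(C(=O)OC(=O)c2c(Cl)cc(Cl)cc2Cl)cc1 | intermediate (not isolated)
30 | (5R,7R,8R,9S)-9-(tert-butyldimethylsilyloxy)-5-hydroxy-8-isopropyl-5-methyl-1-methylidenecyclodec-7-yl 4-(tert-butyldimethylsilyloxy)benzoate | C=C1CCC[C@@](C)(O)C[C@@H](OC(=O)c2ccc(O[Si](C)(C)C(C)(C)C)cc2)[C@@H](C(C)C)[C@@H](O[Si](C)(C)C(C)(C)C)C1 | intermediate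
31 | (5R,7R,8S,9S)-5,9-dihydroxy-8-isopropyl-5-methyl-1-methylidenecyclodec-7-yl 4-hydroxybenzoate | C=C1CCC[C@@](C)(O)C[C@@H](OC(=O)c2ccc(O)cc2)[C@@H](C(C)C)[C@@H](O)C1 | target

**Step count**

Total: 20 steps. Longest linear sequence: 19 steps (steps 1–17, 19 and 20; step 18 is a one-step side branch).

**Three steps most likely to fail**

Step 11. The metal enolate at C2 may expel the neighbouring C3 silanolate (β-elimination to the enone) at the coupling temperature, or the coupled β,γ-unsaturated ketone may drift into conjugation. The fallback forms the C2–C bond without any metal enolate. Starting from 13, a TiCl4-mediated Mukaiyama aldol addition to acetone in CH2Cl2 at −78 °C should give (2S,3S,4S,5S)-5-(tert-butyldimethylsilyloxy)-2-(2-hydroxypropan-2-yl)-4-isopropyl-3-(triethylsilyloxy)cyclohexan-1-one F1. Dehydration of the tertiary alcohol with the Burgess reagent in benzene at 50 °C should then favour loss of a methyl hydrogen, because the conjugated isopropylidene isomer would suffer A1,3 strain with the C3 silyloxy group. The sequence rejoins the route at 16.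

Step 4. Both carbinols of the meso diol are flanked by the isopropyl-bearing carbon, so enzymatic acyl transfer may be slow or poorly selective between the enantiotopic hydroxyls. The fallback replaces the enzyme by a small-molecule catalyst and installs the final silyl group directly. Starting from 5, catalytic enantioselective mono-silylation (TBSCl, i-Pr2NEt, a chiral amino-acid-derived N-methylimidazole Lewis-base catalyst, THF, −40 °C), with the catalyst enantiomer chosen to silylate O–C5, gives 8 in one operation. Compounds 6 and 7 are bypassed and no new compound is needed; the route continues from 8.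

Step 16. Facial selectivity may be poor if the ring conformer with the C7 hydroxyl in the alkene plane competes, which would deliver oxygen to the other face and give the C5 epimer. The fallback moves the epoxidation ahead of TES removal and relies on steric, conformational control instead of metal-directed delivery. Starting from 22, dimethyldioxirane in acetone at −20 °C should epoxidise the trisubstituted alkene in preference to the 1,1-disubstituted one. The bulky triethylsilyloxy group cannot sit in the alkene plane beside the C5 methyl, so only the conformer with C7–H eclipsed should react, and attack on the outer face gives (5R,6R,7S,8S,9S)-9-(tert-butyldimethylsilyloxy)-5,6-epoxy-8-isopropyl-5-methyl-1-methylidene-7-(triethylsilyloxy)cyclodecane F2. Methanolysis of the triethylsilyl ether (PPTS, MeOH, 0 °C) then rejoins the route at 24.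

**Further compounds**

F1 | step 11 | (2S,3S,4S,5S)-5-(tert-butyldimethylsilyloxy)-2-(2-hydroxypropan-2-yl)-4-isopropyl-3-(triethylsilyloxy)cyclohexan-1-one | CC(C)(O)[C@@H]1[C@@H](O[Si](CC)(CC)CC)[C@@H](C(C)C)[C@@H](O[Si](C)(C)C(C)(C)C)CC1=O
F0 | step 4 | none | none
F2 | step 16 | (5R,6R,7S,8S,9S)-9-(tert-butyldimethylsilyloxy)-5,6-epoxy-8-isopropyl-5-methyl-1-methylidene-7-(triethylsilyloxy)cyclodecane | C=C1CCC[C@@]2(C)O[C@@H]2[C@@H](O[Si](CC)(CC)CC)[C@@H](C(C)C)[C@@H](O[Si](C)(C)C(C)(C)C)C1
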